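The data are calculated from invented constants, noise included.

- 4 questions stand before us, and together they come to one decision: should the next run at 31 mM get more free base than 1.50 equiv, when no earlier run has changed that charge?

| flask | electrophile | free base | protonated nucleophile | remark | time |
|---|---|---|---|---|---|
| south | 21 mM | 1.5 equiv | 1.8 equiv | run made earlier |  |
| Monday's | 31 mM | 1.50 equiv | 1.80 equiv |  | 10 d |
| Thursday's | 31 mM | 2.20 equiv | 1.80 equiv |  | 10 d |
| Wednesday's | 31 mM | 3.40 equiv | 1.80 equiv |  | 10 d |

- south (time / h: electrophile / %, target / %): 4.00: 92.1, 7.6; 12.0: 81.6, 15.1; 20.0: 73.0, 21.3; 30.0: 63.3, 27.7; 50.0: 48.8, 37.0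

(standard deviation of a reading: 0.3 percentage points)

- part of the electrophile that has reacted at the end, Monday's
- part of the electrophile that has reacted at the end, Thursday's
- part of the electrophile that has reacted at the end, Wednesday's
- what raising the equivalents of free base from its lowest to its highest value here does to the part of the electrophile that has reacted (changes below 5 percentage points count as none) (it rises / it falls / no change)

- no earlier run changes the charge of free base; that part of a forecast is a guess

- We follow the fraction of electrophile left, not the fraction made. We assume a pseudo-first-order fall, where equal times multiply that fraction by equal factors.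
- In the south run the electrophile falls from 63.3% to 48.8% between 30.0 h and 50.0 h, which reads as a decay constant of 0.0130 h⁻¹.
- That is slower than the 0.0151 h⁻¹ read between 4.00 h and 12.0 h, so we carry the later, lower value.
- Kept up for 10 d, it leaves 4.41% of the electrophile. We call this fraction left at the asked time the room, since any gain in the reacted part from more free base has to come out of the electrophile still left.
- The room is less than the margin of 5 percentage points. We assume that Monday's is no slower than the south run and that more free base does not slow the flask, which is a guess.
- Our reckoning therefore puts Monday's near 95.6% reacted, expects no change across the charges, and keeps 1.50 equiv for the next run.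
- The forecast gives 94%, 96% and 98%, with the trend "no change", saying “Conversion is already near the ceiling”; its first figure lies below ours.
- The flasks give 98.0%, 99.8% and >99.9%, a change of 2 points from the lowest charge to the highest: no change.

    electrophile + nucleophile → acid set free + target (k = 52.9 M⁻¹ h⁻¹)
    nucleophile + acid set free ⇌ protonated nucleophile, settled at all times (K = 59100 M⁻¹)
    acid set free + free base ⇌ salt of the base (K = 12000 M⁻¹, k = 3.58 M⁻¹ h⁻¹)
    target ⇌ isomer of the product (K = 1.40, k = 0.00235 h⁻¹)
    electrophile + acid set free → side product (k = 1.16 M⁻¹ h⁻¹)
    2 nucleophile → self-condensation product (k = 1.02 M⁻¹ h⁻¹)

- Monday's leaves 2.0% of its electrophile, less than the room of 4.41%. We apply the same reckoning to a further flask, like Monday's but with 0.380 equiv of free base. The room holds no term for free base, so it again says 4.41%. That flask leaves 3.8%, with 96.2% reacted. Its free base is the first to run out, down to 1.7% of its charge. Its side product stands at 44.6% of the electrophile charged, more than its target at 36.0%, and Monday's holds 20.7% of side product.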